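77.5% of what the ochre run has made by 15.0 h is still target, and ash repeats that recipe, so I read ash there.

| flask | electrophile | free base | protonated nucleophile | remark | time |
|---|---|---|---|---|---|
| ochre | 0.20 M | 1.2 equiv | 2.5 equiv | run made earlier |  |
| violet | 0.20 M | 1.2 equiv | 1.2 equiv | run made earlier |  |
| blue | 0.20 M | 1.2 equiv | 1.9 equiv | run made earlier |  |
| ash | 0.20 M | 1.20 equiv | 2.50 equiv | everything together at the start | 15 h |
| birch | 0.20 M | 1.20 equiv (fed, over 12 h) | 2.50 equiv | all else is in the flask from the start; the feed brings no volume worth counting | 15 h |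
| cedar | 0.20 M (fed, over 80 min) | 1.20 equiv | 2.50 equiv | all else is in the flask from the start; the feed brings no volume worth counting | 15 h |
| oak | 0.20 M (fed, over 12 h) | 1.20 equiv | 2.50 equiv | all else is in the flask from the start; the feed brings no volume worth counting | 15 h |

| run | time / h | target / % | over-reaction product / % | electrophile / % |
|---|---|---|---|---|
| ochre | 1.33 | 4.8 | 0 | 95.9 |
| ochre | 2.00 | 8.1 | 0.4 | 93.1 |
| ochre | 3.00 | 8.6 | 0 | 90.8 |
| ochre | 4.00 | 9.4 | 0.3 | 90.6 |
| ochre | 6.00 | 16.0 | 0 | 84.2 |
| ochre | 10.0 | 19.7 | 4.0 | 77.9 |
| ochre | 15.0 | 22.7 | 6.6 | 72.0 |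
| violet | 0.667 | 2.2 | 0 | 97.5 |
| violet | 2.00 | 6.3 | 0 | 94.1 |
| violet | 3.00 | 7.3 | 0 | 91.5 |
| violet | 5.00 | 10.8 | 0.9 | 89.6 |
| violet | 8.00 | 12.8 | 2.7 | 86.6 |
| violet | 10.0 | 14.9 | 1.2 | 82.6 |
| violet | 12.0 | 16.6 | 4.2 | 81.5 |
| blue | 1.00 | 2.2 | 0 | 97.3 |
| blue | 1.33 | 3.2 | 0 | 95.9 |
| blue | 2.00 | 4.3 | 0 | 95.3 |
| blue | 3.00 | 6.7 | 0.8 | 92.1 |
| blue | 5.00 | 10.5 | 0.4 | 88.0 |
| blue | 8.00 | 15.5 | 2.0 | 83.6 |
| blue | 12.0 | 20.2 | 3.4 | 77.7 |

(standard deviation of a reading: 1 percentage point)



- the best flask by share of target in target plus over-reaction product; "all alike" if 1.5 percentage points covers them all (ash / birch / cedar / oak / all alike)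
- share of target in target plus over-reaction product at the end, ash
- share of target in target plus over-reaction product at the end, birch
- share of target in target plus over-reaction product at the end, cedar
- share of target in target plus over-reaction product at the end, oak

Electrophile is charged at one equivalent against 1.2 equiv of free base. I write its balance: in ochre at the end, electrophile, target and over-reaction product sum to 101%, and each of these readings carries a scatter of 1 percentage point. So target plus over-reaction product counts what was made, and over-reaction product is the made part that has aged on.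

My rule is that the share lost equals the ageing rate times the mean age of what was made. The ageing rate, the fraction of target passing on per hour, reads 0.0300 h⁻¹ in ochre, taking roughly steady making, so a mean age of half the time. Violet reads 0.0337 h⁻¹ and blue 0.0240 h⁻¹, a spread I put down to the scatter.

Now I bracket oak. Target made at the very start keeps 63.7%, and target made at the very end stays whole. I tighten both sides. Oak's target is no older than steady making from the start, which gives a floor of 77.5%. If making simply follows the electrophile fed, rising to 12 h and then level, the mean age is 5.17 h, which gives a ceiling of 84.5%. Ochre's making fades, and fading makes target older, so I hold that as the top. Cedar's feed ends at 80 min, so cedar stays near ash. The runs never varied free base, so I leave birch unplaced inside the bracket and commit to oak.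

The forecast says oak, with ash 78%, birch 81.5%, cedar 78.5% and oak 83%, on the ground that “selectivity mostly tracks conversion”. Its oak lies inside my bracket.

The flask gives oak as best, with ash 77.4%, birch 82.6%, cedar 78.3% and oak 84.5%.

    electrophile + nucleophile → acid set free + target (k = 0.340 M⁻¹ h⁻¹)
    nucleophile + acid set free ⇌ protonated nucleophile, settled at all times (K = 2200 M⁻¹)
    acid set free + free base ⇌ salt of the base, settled at all times (K = 443 M⁻¹)
    target → over-reaction product (k = 0.0294 h⁻¹)

Oak stands at my ceiling of 84.5%, which by the ageing rate is a mean age of 5.17 h. The neighbouring flask is ash with 0.480 equiv of free base, read at 15.0 h. With steady making, its time gives the same mean age as ash, so the ageing rate gives 77.5% again. Ash keeps electrophile at 71.2%. The neighbour keeps 83.4%, with target 12.8% and over-reaction product 3.76%, and its share is 77.3%.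

(All runs are simulated with made-up constants; scatter was added.)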